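## The problem

The target is a flavonol. Ring A (C4a, C5–C8, C8a) carries hydroxyls at C5 and C7, ring C is the 3-hydroxy-4-pyranone, and ring B at C2 is 4-hydroxy-3-methoxyphenyl. C8 bears a 1-(4-hydroxy-3,5-dimethoxyphenyl)ethyl group whose benzylic carbon, of (R) configuration, is the only stereocentre. With no second stereocentre to relay from, it has to be set by a catalyst or reagent. Once set, it is a diarylmethine between two very electron-rich rings, so strong acid (ionisation, retro-Friedel–Crafts) and hydrogen-abstracting oxidants threaten it, whereas base is harmless as long as the carbon is never α to a carbonyl. C6 and C8 of a phloroglucinol ring are electronically alike, so attaching the side chain to a preformed ring A would give neither regiocontrol nor stereocontrol. The five free hydroxyls and the enolic 3-hydroxy-4-pyranone make the final compound sensitive to air and base, so it should appear only in the last step, and three methyl ethers must survive the unmasking. The enabling feature is that C4, ring A and the C8 substituent together are an acylphloroglucinol, a folded tetraketide: C8a is the carbon of a terminal ester, C8 its α-carbon, and the stereocentre sits β to that ester, where conjugate addition of an aryl group to a crotonate places it.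

## Retrosynthesis

**18 from 17.** The four O–benzyl bonds of 17 are cut last. Benzyl serves all four masked phenols (C5, C7, C4′ and the side-chain phenol) because one neutral hydrogenolysis frees them together. Methyl ethers could not be removed without touching the three methoxy groups of the target, and acid-labile acetals would expose the diarylmethine to acid at the very end. The forward step only has to spare the C2=C3 bond and the benzylic C–C bonds.

**17 from 15.** The C3–O bond is cut, leading to flavone 15; forward, 15 is epoxidised to 16 and the epoxide is opened by acid. Carrying the oxygen from the start on the acetyl methyl group would load the key cyclisation with an α-alkoxy ketone. Oxidising a chalcone with alkaline peroxide tends to give aurones when the position that becomes C5 is oxygenated. The price of the chosen cut is that the oxidant must prefer the C2=C3 bond to the benzylic C–H of the side chain.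

**15 from 14, and 14 from 11 and 13.** The O1–C2 bond is cut (cyclodehydration of diketone 14), then the bond between C3 and the aroyl carbon (aroylation of methyl ketone 11 with acid chloride 13, made from acid 12). This is the classical flavone disconnection and splits the molecule into ring B as a commercial benzoic acid and an acetophenone holding everything else. It requires a free phenol where O1 will be and a masked one where the C5 oxygen will be, so ring C can close only towards the side chain. Aroylating the enolate carbon directly avoids esterifying a hindered phenol.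

**11 from 10.** The two ring A benzyl ethers are cut to give triol 10. The simplification is small, but the whole task of telling the three phenols apart falls on this one step. The phenol para to the acetyl group and the unhindered ortho phenol must react; the ortho phenol next to the side chain must not.

**10 from 9 (key).** Ring A is opened at C4a–C8a (flavonol numbering; C6–C1 of the octanoate), unfolding the acetophenone into triketo ester 9. The neighbouring cut, alkylation of a preformed acylphloroglucinol at the future C8, leaves both regiochemistry and configuration open. Here the side chain is on the ester α-carbon, so it must end between two ring oxygens next to the later O1, and its stereocentre is already present and only carried along. The precursor is acyclic, has one stereocentre and consists of an aryl-substituted butanoate plus three acetyl units. The forward reaction must be a Claisen, not an aldol, closure and must tolerate a tertiary carbon next to the ester.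

**9 from 8, 7 and 5.** The chain is cut at C6–C7, C4–C5 and C2–C3, removing one acetyl group each time, through diketo ester 8 and keto ester 7 to butanoate 5; amide 6 is the acetyl donor throughout. Growing from the ester end follows the order of acidity (ester enolate, dianion, trianion), so each new carbanion forms at the chain terminus. An N-methoxy-N-methylamide holds its tetrahedral adduct until work-up, so the increasingly acidic products cannot quench the nucleophile. A more convergent union of a preformed diketone dianion with an activated malonyl unit carrying the side chain was set aside: such an acyl donor has an acidic hydrogen between its carbonyls and would be deprotonated, not attacked.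

**5 from 2 and 3, and 2 from 1.** The aryl–C3 bond of 5 is cut, giving crotonate 3 and an aryl nucleophile (borate 4) from bromide 2, the benzyl ether of phenol 1. A rhodium–BINAP conjugate addition forms this bond and the only stereocentre in one catalytic step from achiral materials. Hydrogenating a β-aryl crotonate would need a geometrically pure trisubstituted alkene and one more C–C bond-forming step; an auxiliary-based addition costs extra steps and is kept as a fallback. The stereocentre is β to the ester and therefore safe in all later base chemistry.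

## Roads not taken

**Alternative 1:** The cut is C4–C4a of ring C.
- Forward step: the (Z)-3-aryloxy-3-arylacrylic acid A2, whose aryloxy group is ring A already carrying the side chain, is activated with (CF3CO)2O and acylates the one free position ortho to the ether oxygen. This gives flavone A3, identical in structure to 15. A2 would come from phenol A1 by conjugate addition to an arylpropiolic ester and hydrolysis.
- Merits: ring C closes with no regiochemical choice, since the other ortho position of A1 is blocked by the side chain. No phenol has to be distinguished from another, and the union is convergent.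
- Weak points: A1, a phloroglucinol with the chiral side chain between two oxygens, is the hard part of the problem and the key step does nothing for it. The acylation runs in trifluoroacetic acid and anhydride on a ring A with three oxygen donors and no deactivating carbonyl, which invites ipso-protonation and loss or racemisation of the doubly benzylic group. The phenol that must add to the alkyne is hindered, and the Z geometry must be controlled. The product is still a flavone, so C3 hydroxylation remains.
- Comparison: Alternative 1 is better on the regiochemistry of pyranone closure, which the chosen plan secures only through a selective benzylation (step 7). Against this, the chosen plan builds ring A and places the side chain in one operation from the product of the asymmetric step, and it exposes the stereocentre to acid only after ring A carries a carbonyl.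

**Alternative 2:** Ring A is assembled around the side chain from cyclobutenone A4 and siloxyalkyne A5.
- Forward step: heating opens A4 to a vinylketene, which adds [2+2] to A5; the adduct reopens and closes by 6π electrocyclisation to phenol A6.
- Merits: the three ring A oxygens emerge fully differentiated (free hydroxyl, silyl ether, benzyl ether), which the chosen plan cannot match. Regiochemistry follows from the mechanism and the conditions are neutral.
- Weak points: A5 carries the stereocentre at the propargylic position and would be made from an α-arylpropanoic ester by strongly basic ynolate chemistry, where the centre is α to a carbonyl and prone to racemise. In the chosen plan it is never α to a carbonyl. A6 also lacks C4, so an acyl group must still be introduced ortho-selectively on a ring with two open positions before any flavonol chemistry starts.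
- Comparison: Alternative 2 wins on oxygen differentiation. The chosen plan sets against it an acetophenone with the acetyl group already in place and a stereocentre that is configurationally safe from the step that creates it.

**Alternative 3:** The cuts are C3–C4 and O1–C2.
- Forward step: a triazolium-derived carbene converts the hindered salicylaldehyde A7 into its acyl anion equivalent, which adds to the aldehyde of arylglyoxal A8. The phenol then closes onto the ketone and water is lost, giving flavonol A9, identical in structure to 17.
- Merits: the flavonol oxidation level is delivered directly, so no separate C3 hydroxylation is needed. That step (step 11) is the one in the chosen plan most likely to touch the benzylic C–H, so on this point Alternative 3 is clearly better. It is also convergent.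
- Weak points: the cross-benzoin needs the carbene to choose the less reactive aldehyde. A7 is di-ortho-substituted and electron-rich, the type that forms the Breslow intermediate most reluctantly, while A8 is the more electrophilic partner and prone to self-condensation. The closing phenol is hindered. A7 also presupposes ring A with the side chain installed and the phenols differentiated, as much prior work as compound 11.
- Comparison: the chosen plan needs two more steps and an oxidation, but every step from 11 to 17 is a standard flavonoid transformation, and its key step creates the ring A that Alternative 3 takes for granted.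

Key step: step 6

Assumptions on the chemistry:
- Compounds 6 and 12 (the benzyl ether of vanillic acid) are purchased.
- The sense of induction in step 2 is assigned by analogy with (E)-crotonates under rhodium–BINAP catalysis, where (S)-BINAP gives (R)-3-arylbutanoates. It would be confirmed on 5; if it proved opposite, (S)-BINAP would be used.
- Compounds 7, 8 and 9 are mixtures of C2 epimers and keto–enol forms, which is irrelevant because C2 becomes an aromatic carbon in step 6.

## Route

Step 1
Reactants: 1 4-bromo-2,6-dimethoxyphenol
Product: 2 2-(benzyloxy)-5-bromo-1,3-dimethoxybenzene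
Conditions: BnBr, K2CO3, DMF, 60 °C
Reagents that add atoms: benzyl bromide, BrCc1ccccc1
Why: Williamson ether synthesis; the 2,6-dimethoxyphenoxide is hindered but still readily O-benzylated, and the benzyl ether withstands the organolithium, enolate and alkoxide chemistry that follows and leaves with the other benzyl groups in step 12.

Step 2
Reactants: 2 2-(benzyloxy)-5-bromo-1,3-dimethoxybenzene; 3 methyl (2E)-but-2-enoate
Product: 5 methyl (3S)-3-[4-(benzyloxy)-3,5-dimethoxyphenyl]butanoate, via lithium aryltrimethoxyborate 4 (not isolated)
Conditions: n-BuLi, THF, −78 °C; B(OMe)3, −78 °C to rt; then 3, Rh(acac)(C2H4)2 (3 mol %), (R)-BINAP, H2O (1 equiv), 1,4-dioxane, 100 °C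
Reagents that add atoms: trimethyl borate, COB(OC)OC, and n-butyllithium, [Li]CCCC (boron, methoxy groups and lithium of intermediate 4; no atom of either remains in 5)
Why: Bromine–lithium exchange and borate formation, then Hayashi–Miyaura asymmetric 1,4-addition: the aryl group passes from boron to BINAP-bound rhodium, adds to one enantioface of the (E)-enoate, and water cleaves the rhodium enolate. The C3 stereocentre is set by the ligand, (R)-BINAP being expected to give the (S) ester; in-situ lithium aryltrimethoxyborates are known to serve enoates better than free boronic acids.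

Step 3
Reactants: 5 methyl (3S)-3-[4-(benzyloxy)-3,5-dimethoxyphenyl]butanoate; 6 N-methoxy-N-methylacetamide
Product: 7 methyl (3S)-2-acetyl-3-[4-(benzyloxy)-3,5-dimethoxyphenyl]butanoate (both C2 epimers)
Conditions: LiN(i-Pr)2, THF, −78 °C; then 6, −78 to 0 °C; aq. NH4Cl
Reagents that add atoms: none
Why: Crossed Claisen acylation of a lithium ester enolate with an N-methoxy-N-methylamide; the chelated tetrahedral adduct persists until work-up, so the more acidic β-keto ester never meets unreacted enolate. The new C2 centre is epimerisable and irrelevant, and the C3 stereocentre, β to the ester, is not deprotonated.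

Step 4
Reactants: 7 methyl (3S)-2-acetyl-3-[4-(benzyloxy)-3,5-dimethoxyphenyl]butanoate; 6 N-methoxy-N-methylacetamide
Product: 8 methyl 2-{(1S)-1-[4-(benzyloxy)-3,5-dimethoxyphenyl]ethyl}-3,5-dioxohexanoate
Conditions: LiN(i-Pr)2 (2.2 equiv), THF, −78 to 0 °C; then 6, −78 to 0 °C; aq. NH4Cl
Reagents that add atoms: none
Why: Acylation of a β-keto ester dianion: the first equivalent of base removes H2, the second an acetyl proton, and the terminal carbanion, the more basic and nucleophilic site, adds to 6 to give a stable chelate that releases the 3,5-diketo ester on work-up.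

Step 5
Reactants: 8 methyl 2-{(1S)-1-[4-(benzyloxy)-3,5-dimethoxyphenyl]ethyl}-3,5-dioxohexanoate; 6 N-methoxy-N-methylacetamide
Product: 9 methyl 2-{(1S)-1-[4-(benzyloxy)-3,5-dimethoxyphenyl]ethyl}-3,5,7-trioxooctanoate
Conditions: LiN(i-Pr)2 (3.3 equiv), THF, −78 to −20 °C; then 6, −78 to 0 °C; cold dilute HCl
Reagents that add atoms: none
Why: Acylation of a 3,5-diketo ester trianion at its terminal methyl carbanion, the known way to 3,5,7-triketo esters; full deprotonation at C2, C4 and C6 keeps the ester and ketones masked as enolates, so the chain does not condense with itself before the quench.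

Step 6
Reactants: 9 methyl 2-{(1S)-1-[4-(benzyloxy)-3,5-dimethoxyphenyl]ethyl}-3,5,7-trioxooctanoate
Product: 10 1-{3-[(1R)-1-(4-benzyloxy-3,5-dimethoxyphenyl)ethyl]-2,4,6-trihydroxyphenyl}ethanone
Conditions: Mg(OMe)2, MeOH, rt to 65 °C; then 1 M HCl
Reagents that add atoms: none
Why: Mg(OMe)2 turns 9 into a chelated polyenolate; the carbanion at C6, between the C5 and C7 carbonyls (the future C4a), adds to the ester carbonyl C1 (the future C8a), methoxide leaves, and the 2-acetylcyclohexane-1,3,5-trione enolises three times to the aromatic acetophenone. This is an intramolecular Claisen (Dieckmann-type) condensation, and the closest known reactions are the alkoxide-induced cyclisations of 3,5,7-triketo esters and of tetraacetic lactone to acylphloroglucinols. Ring A closes in the 6-exo-trig mode, the ester C=O lying outside the new ring. No stereocentre is formed; the existing one is β to C1 and C3, cannot enolise and is carried through unchanged, its descriptor changing from S to R only because C2 becomes an aromatic carbon of higher priority. The selectivity needed is Claisen over aldol and over lactonisation: the aldol fold through C2 would build a quaternary carbon that cannot aromatise and can revert, the other aldol fold needs the unactivated terminal methyl as nucleophile, and O-acylation to a pyranone is reversible in methanol whereas aromatisation is not. Because the arylethyl group sits on the α-carbon of the ester, it must end between two ring oxygens and next to the hydroxyl that later becomes O1, which fixes C8 without any choice between C6 and C8.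

Step 7
Reactants: 10 1-{3-[(1R)-1-(4-benzyloxy-3,5-dimethoxyphenyl)ethyl]-2,4,6-trihydroxyphenyl}ethanone
Product: 11 1-{4,6-bis(benzyloxy)-3-[(1R)-1-(4-benzyloxy-3,5-dimethoxyphenyl)ethyl]-2-hydroxyphenyl}ethanone
Conditions: BnBr (2.1 equiv), K2CO3, acetone, 56 °C
Reagents that add atoms: benzyl bromide, BrCc1ccccc1
Why: Williamson benzylation under mild carbonate conditions: the hydroxyl para to the acetyl group is the most acidic and reacts first; of the two chelated ortho hydroxyls, the one at C6 has a hydrogen neighbour, whereas the one at C2 is shielded by the arylethyl group and held in the stronger hydrogen bond, so it should remain. Selective 4,6-dialkylation of 3-substituted phloroacetophenones in this sense is known.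

Step 8
Reactants: 12 4-(benzyloxy)-3-methoxybenzoic acid
Product: 13 4-(benzyloxy)-3-methoxybenzoyl chloride
Conditions: (COCl)2, cat. DMF, CH2Cl2, 0 °C to rt
Reagents that add atoms: oxalyl chloride, O=C(Cl)C(Cl)=O
Why: Standard acid chloride formation through the Vilsmeier-type chloroiminium species from DMF and oxalyl chloride; the benzyl and methyl ethers are inert.

Step 9
Reactants: 11 1-{4,6-bis(benzyloxy)-3-[(1R)-1-(4-benzyloxy-3,5-dimethoxyphenyl)ethyl]-2-hydroxyphenyl}ethanone; 13 4-(benzyloxy)-3-methoxybenzoyl chloride
Product: 14 1-{4,6-bis(benzyloxy)-3-[(1R)-1-(4-benzyloxy-3,5-dimethoxyphenyl)ethyl]-2-hydroxyphenyl}-3-[4-(benzyloxy)-3-methoxyphenyl]propane-1,3-dione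
Conditions: LiN(SiMe3)2 (3.5 equiv), THF, −78 °C; then 13, −78 °C to rt; aq. NH4Cl
Reagents that add atoms: none
Why: Baker–Venkataraman-type construction of the 1,3-diketone done directly on carbon: excess base forms the phenoxide–enolate of 11, the enolate carbon is aroylated by 13, and a third equivalent of base traps the acidic diketone. C-Aroylation of lithium polyanions of 2-hydroxyacetophenones is known and avoids esterifying the hindered phenol first.

Step 10
Reactants: 14 1-{4,6-bis(benzyloxy)-3-[(1R)-1-(4-benzyloxy-3,5-dimethoxyphenyl)ethyl]-2-hydroxyphenyl}-3-[4-(benzyloxy)-3-methoxyphenyl]propane-1,3-dione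
Product: 15 5,7-bis(benzyloxy)-2-[4-(benzyloxy)-3-methoxyphenyl]-8-[(1R)-1-(4-benzyloxy-3,5-dimethoxyphenyl)ethyl]-4H-chromen-4-one
Conditions: TsOH·H2O (cat.), toluene, 90 °C
Reagents that add atoms: none
Why: Acid-catalysed cyclodehydration: the free phenol adds to the aryl ketone and the 2-hydroxychromanone loses water; only the hydroxyl next to the arylethyl group is free, so O1 is bound to C8a and the side chain is at C8. Catalytic sulfonic acid in toluene is used in place of hot mineral acid to spare the benzyl ethers and the diarylmethine centre.

Step 11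
Reactants: 15 5,7-bis(benzyloxy)-2-[4-(benzyloxy)-3-methoxyphenyl]-8-[(1R)-1-(4-benzyloxy-3,5-dimethoxyphenyl)ethyl]-4H-chromen-4-one
Product: 17 5,7-bis(benzyloxy)-2-[4-(benzyloxy)-3-methoxyphenyl]-8-[(1R)-1-(4-benzyloxy-3,5-dimethoxyphenyl)ethyl]-3-hydroxy-4H-chromen-4-one, via flavone 2,3-epoxide 16 (not isolated)
Conditions: dimethyldioxirane, acetone/CH2Cl2, 0 °C; then TsOH·H2O (cat.), CH2Cl2, rt
Reagents that add atoms: dimethyldioxirane, CC1(C)OO1
Why: Epoxidation of the enol-ether-like C2=C3 bond by the dioxirane, then acid-induced opening of the epoxide at C2 (cation stabilised by O1 and ring B) and loss of H3 give the 3-hydroxyflavone, a known two-stage oxidation of protected flavones. The epoxide stereocentres are destroyed again, and the cold, neutral oxidation is meant to leave the hindered benzylic C–H alone.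

Step 12
Reactants: 17 5,7-bis(benzyloxy)-2-[4-(benzyloxy)-3-methoxyphenyl]-8-[(1R)-1-(4-benzyloxy-3,5-dimethoxyphenyl)ethyl]-3-hydroxy-4H-chromen-4-one
Product: 18 3,5,7-trihydroxy-2-(4-hydroxy-3-methoxyphenyl)-8-[(1R)-1-(4-hydroxy-3,5-dimethoxyphenyl)ethyl]-4H-chromen-4-one
Conditions: H2 (1 atm), Pd/C, THF/MeOH, rt
Reagents that add atoms: none
Why: Hydrogenolysis of four aryl benzyl ethers over Pd/C under neutral conditions; the C–C bonds at the diarylmethine carbon, the methyl ethers and the C2=C3 bond of the flavonol should be untouched at one atmosphere.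

## Compound list

1 | 4-bromo-2,6-dimethoxyphenol | COc1cc(Br)cc(OC)c1O | starting material
2 | 2-(benzyloxy)-5-bromo-1,3-dimethoxybenzene | COc1cc(Br)cc(OC)c1OCc1ccccc1 | intermediate
3 | methyl (2E)-but-2-enoate | C/C=C/C(=O)OC | starting material
4 | lithium [4-(benzyloxy)-3,5-dimethoxyphenyl]trimethoxyborate | [Li+].CO[B-](OC)(OC)c1cc(OC)c(OCc2ccccc2)c(OC)c1 | intermediate (not isolated)
5 | methyl (3S)-3-[4-(benzyloxy)-3,5-dimethoxyphenyl]butanoate | COC(=O)C[C@H](C)c1cc(OC)c(OCc2ccccc2)c(OC)c1 | intermediate
6 | N-methoxy-N-methylacetamide | CC(=O)N(C)OC | starting material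
7 | methyl (3S)-2-acetyl-3-[4-(benzyloxy)-3,5-dimethoxyphenyl]butanoate (C2 epimers) | COC(=O)C(C(C)=O)[C@H](C)c1cc(OC)c(OCc2ccccc2)c(OC)c1 | intermediate
8 | methyl 2-{(1S)-1-[4-(benzyloxy)-3,5-dimethoxyphenyl]ethyl}-3,5-dioxohexanoate (C2 epimers) | COC(=O)C(C(=O)CC(C)=O)[C@H](C)c1cc(OC)c(OCc2ccccc2)c(OC)c1 | intermediate
9 | methyl 2-{(1S)-1-[4-(benzyloxy)-3,5-dimethoxyphenyl]ethyl}-3,5,7-trioxooctanoate (C2 epimers) | COC(=O)C(C(=O)CC(=O)CC(C)=O)[C@H](C)c1cc(OC)c(OCc2ccccc2)c(OC)c1 | intermediate
10 | 1-{3-[(1R)-1-(4-benzyloxy-3,5-dimethoxyphenyl)ethyl]-2,4,6-trihydroxyphenyl}ethanone | CC(=O)c1c(O)cc(O)c([C@H](C)c2cc(OC)c(OCc3ccccc3)c(OC)c2)c1O | intermediate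
11 | 1-{4,6-bis(benzyloxy)-3-[(1R)-1-(4-benzyloxy-3,5-dimethoxyphenyl)ethyl]-2-hydroxyphenyl}ethanone | CC(=O)c1c(OCc2ccccc2)cc(OCc2ccccc2)c([C@H](C)c2cc(OC)c(OCc3ccccc3)c(OC)c2)c1O | intermediate
12 | 4-(benzyloxy)-3-methoxybenzoic acid | COc1cc(C(=O)O)ccc1OCc1ccccc1 | starting material
13 | 4-(benzyloxy)-3-methoxybenzoyl chloride | COc1cc(C(Cl)=O)ccc1OCc1ccccc1 | intermediate
14 | 1-{4,6-bis(benzyloxy)-3-[(1R)-1-(4-benzyloxy-3,5-dimethoxyphenyl)ethyl]-2-hydroxyphenyl}-3-[4-(benzyloxy)-3-methoxyphenyl]propane-1,3-dione | COc1cc(C(=O)CC(=O)c2c(OCc3ccccc3)cc(OCc3ccccc3)c([C@H](C)c3cc(OC)c(OCc4ccccc4)c(OC)c3)c2O)ccc1OCc1ccccc1 | intermediate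
15 | 5,7-bis(benzyloxy)-2-[4-(benzyloxy)-3-methoxyphenyl]-8-[(1R)-1-(4-benzyloxy-3,5-dimethoxyphenyl)ethyl]-4H-chromen-4-one | COc1cc(-c2cc(=O)c3c(OCc4ccccc4)cc(OCc4ccccc4)c([C@H](C)c4cc(OC)c(OCc5ccccc5)c(OC)c4)c3o2)ccc1OCc1ccccc1 | intermediate
16 | 2,3-epoxide of 15: 5,7-bis(benzyloxy)-2-[4-(benzyloxy)-3-methoxyphenyl]-8-[(1R)-1-(4-benzyloxy-3,5-dimethoxyphenyl)ethyl]-2,3-epoxy-2,3-dihydro-4H-chromen-4-one (epoxide carbons as a mixture) | O=C1C2OC2(c3ccc(OCc4ccccc4)c(OC)c3)Oc5c1c(OCc6ccccc6)cc(OCc7ccccc7)c5[C@H](C)c8cc(OC)c(OCc9ccccc9)c(OC)c8 | intermediate (not isolated)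
17 | 5,7-bis(benzyloxy)-2-[4-(benzyloxy)-3-methoxyphenyl]-8-[(1R)-1-(4-benzyloxy-3,5-dimethoxyphenyl)ethyl]-3-hydroxy-4H-chromen-4-one | COc1cc(-c2oc3c([C@H](C)c4cc(OC)c(OCc5ccccc5)c(OC)c4)c(OCc4ccccc4)cc(OCc4ccccc4)c3c(=O)c2O)ccc1OCc1ccccc1 | intermediate
18 | 3,5,7-trihydroxy-2-(4-hydroxy-3-methoxyphenyl)-8-[(1R)-1-(4-hydroxy-3,5-dimethoxyphenyl)ethyl]-4H-chromen-4-one | COc1cc(-c2oc3c([C@H](C)c4cc(OC)c(O)c(OC)c4)c(O)cc(O)c3c(=O)c2O)ccc1O | target

## Step count and least certain steps

Total: 12 steps. Longest linear sequence: 11 steps (steps 1–7 and 9–12, from 1 to 18); step 8 is a one-step branch.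

**Step 6 (key step).** C-Acylation at an ester carbonyl whose α-carbon is tertiary and carries a bulky group may be slow. Methoxide-induced retro-Claisen scission of the polyketone chain, or lactonisation through an enol oxygen, could then drain the material. The fallback replaces the oxygen ester with a thioester, a far better acyl donor, and closes the ring without any alkoxide.
- It sets out from 5. Me2AlS-t-Bu (from AlMe3 and 2-methylpropane-2-thiol, CH2Cl2) converts the methyl ester into S-tert-butyl (3S)-3-[4-(benzyloxy)-3,5-dimethoxyphenyl]butanethioate F1.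
- The three acetylations of steps 3 to 5 with 6 (enolate, dianion, trianion) give in turn S-tert-butyl (3S)-2-acetyl-3-[4-(benzyloxy)-3,5-dimethoxyphenyl]butanethioate F2, S-tert-butyl 2-{(1S)-1-[4-(benzyloxy)-3,5-dimethoxyphenyl]ethyl}-3,5-dioxohexanethioate F3 and S-tert-butyl 2-{(1S)-1-[4-(benzyloxy)-3,5-dimethoxyphenyl]ethyl}-3,5,7-trioxooctanethioate F4.
- F4 is cyclised with a non-nucleophilic base (LiN(SiMe3)2, THF, −78 °C to rt) with loss of the thiol, and the route is rejoined at 10. The same C4a–C8a bond is formed.

**Step 5.** Deprotonation at the hindered C2 of 8 may be incomplete. The lower anion could then transfer protons or attack its own ester, so that conversion stalls or the chain condenses early. The fallback brings in C5–C8 as one piece with the last ketone masked, needing only a dianion.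
- It sets out from 7. The dianion of 7 (as in step 4, two equivalents because the product is deprotonated as it forms, unreacted 7 being recovered) is acylated with commercial ethyl 2-(2-methyl-1,3-dioxolan-2-yl)acetate.
- This gives methyl 2-{(1S)-1-[4-(benzyloxy)-3,5-dimethoxyphenyl]ethyl}-6-(2-methyl-1,3-dioxolan-2-yl)-3,5-dioxohexanoate F5.
- Dilute aqueous HCl in THF removes the dioxolane, and the route is rejoined at 9, replacing steps 4 and 5.

**Step 7.** Site selectivity between the two hydrogen-bonded ortho hydroxyls may be lost, or alkylation may run on to the tribenzyl ether. The fallback alkylates exhaustively and differentiates by cleavage instead.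
- It sets out from 10. Excess BnBr with K2CO3 in DMF at 80 °C gives 1-{2,4,6-tris(benzyloxy)-3-[(1R)-1-(4-benzyloxy-3,5-dimethoxyphenyl)ethyl]phenyl}ethanone F6.
- MgBr2·OEt2 in toluene/Et2O removes a benzyl group only from an oxygen ortho to the carbonyl, through chelation. Of the two such ethers, the one also flanked by the arylethyl group is twisted out of the ring plane and is the more basic and more strained, so it should be cleaved first.
- The route is rejoined at 11.

**Step 11.** Epoxidation of the vinylogous ester is slow, so the dioxirane may instead oxidise the tertiary, doubly benzylic C–H of the side chain or the benzyl ethers. The fallback hydroxylates C3 through a carbanion, with no hydrogen-abstracting oxidant.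
- It sets out from 15. LiN(i-Pr)2 in THF at −78 °C lithiates C3, the known site of deprotonation of flavones.
- B(OMe)3 traps the anion as dimethyl {5,7-bis(benzyloxy)-2-[4-(benzyloxy)-3-methoxyphenyl]-8-[(1R)-1-(4-benzyloxy-3,5-dimethoxyphenyl)ethyl]-4-oxo-4H-chromen-3-yl}boronate F7.
- H2O2/AcOH oxidises the C–B bond, and the route is rejoined at 17.

**Step 2.** Facial selectivity may be incomplete with the small methyl ester, and the electron-rich aryl borate may protodeboronate at 100 °C. The fallback uses auxiliary control.
- (4R)-4-Phenyl-1,3-oxazolidin-2-one is acylated (n-BuLi, then (E)-but-2-enoyl chloride) to (4R)-3-[(2E)-but-2-enoyl]-4-phenyl-1,3-oxazolidin-2-one F8.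
- It sets out from 2, which with magnesium in THF gives [4-(benzyloxy)-3,5-dimethoxyphenyl]magnesium bromide F9.
- Conjugate addition of F9 to F8 mediated by CuBr·SMe2, from the face opposite the phenyl group of the chelated s-cis imide, gives (4R)-3-{(3S)-3-[4-(benzyloxy)-3,5-dimethoxyphenyl]butanoyl}-4-phenyl-1,3-oxazolidin-2-one F10. A minor diastereomer would be removable by crystallisation or chromatography.
- NaOMe in MeOH at 0 °C releases the auxiliary, and the route is rejoined at 5.

## Further compounds

F1 | step 6 | S-tert-butyl (3S)-3-[4-(benzyloxy)-3,5-dimethoxyphenyl]butanethioate | CC(C)(C)SC(=O)C[C@H](C)c1cc(OC)c(OCc2ccccc2)c(OC)c1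
F2 | step 6 | S-tert-butyl (3S)-2-acetyl-3-[4-(benzyloxy)-3,5-dimethoxyphenyl]butanethioate | CC(C)(C)SC(=O)C(C(C)=O)[C@H](C)c1cc(OC)c(OCc2ccccc2)c(OC)c1
F3 | step 6 | S-tert-butyl 2-{(1S)-1-[4-(benzyloxy)-3,5-dimethoxyphenyl]ethyl}-3,5-dioxohexanethioate | CC(C)(C)SC(=O)C(C(=O)CC(C)=O)[C@H](C)c1cc(OC)c(OCc2ccccc2)c(OC)c1
F4 | step 6 | S-tert-butyl 2-{(1S)-1-[4-(benzyloxy)-3,5-dimethoxyphenyl]ethyl}-3,5,7-trioxooctanethioate | CC(C)(C)SC(=O)C(C(=O)CC(=O)CC(C)=O)[C@H](C)c1cc(OC)c(OCc2ccccc2)c(OC)c1
F5 | step 5 | methyl 2-{(1S)-1-[4-(benzyloxy)-3,5-dimethoxyphenyl]ethyl}-6-(2-methyl-1,3-dioxolan-2-yl)-3,5-dioxohexanoate | COC(=O)C(C(=O)CC(=O)CC1(C)OCCO1)[C@H](C)c1cc(OC)c(OCc2ccccc2)c(OC)c1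
F6 | step 7 | 1-{2,4,6-tris(benzyloxy)-3-[(1R)-1-(4-benzyloxy-3,5-dimethoxyphenyl)ethyl]phenyl}ethanone | CC(=O)c1c(OCc2ccccc2)cc(OCc2ccccc2)c([C@H](C)c2cc(OC)c(OCc3ccccc3)c(OC)c2)c1OCc1ccccc1
F7 | step 11 | dimethyl {5,7-bis(benzyloxy)-2-[4-(benzyloxy)-3-methoxyphenyl]-8-[(1R)-1-(4-benzyloxy-3,5-dimethoxyphenyl)ethyl]-4-oxo-4H-chromen-3-yl}boronate | COB(OC)c1c(-c2ccc(OCc3ccccc3)c(OC)c2)oc2c([C@H](C)c3cc(OC)c(OCc4ccccc4)c(OC)c3)c(OCc3ccccc3)cc(OCc3ccccc3)c2c1=O
F8 | step 2 | (4R)-3-[(2E)-but-2-enoyl]-4-phenyl-1,3-oxazolidin-2-one | C/C=C/C(=O)N1[C@H](c2ccccc2)COC1=O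
F9 | step 2 | [4-(benzyloxy)-3,5-dimethoxyphenyl]magnesium bromide | COc1cc([Mg]Br)cc(OC)c1OCc1ccccc1
F10 | step 2 | (4R)-3-{(3S)-3-[4-(benzyloxy)-3,5-dimethoxyphenyl]butanoyl}-4-phenyl-1,3-oxazolidin-2-one | O=C(C[C@H](C)c1cc(OC)c(OCc2ccccc2)c(OC)c1)N1[C@H](c2ccccc2)COC1=O
A1 | alternative 1 | 3,5-bis(benzyloxy)-2-[(1R)-1-(4-benzyloxy-3,5-dimethoxyphenyl)ethyl]phenol | Oc1cc(OCc2ccccc2)cc(OCc2ccccc2)c1[C@H](C)c1cc(OC)c(OCc2ccccc2)c(OC)c1
A2 | alternative 1 | (2Z)-3-{3,5-bis(benzyloxy)-2-[(1R)-1-(4-benzyloxy-3,5-dimethoxyphenyl)ethyl]phenoxy}-3-[4-(benzyloxy)-3-methoxyphenyl]prop-2-enoic acid | OC(=O)/C=C(\Oc1cc(OCc2ccccc2)cc(OCc2ccccc2)c1[C@H](C)c1cc(OC)c(OCc2ccccc2)c(OC)c1)c1ccc(OCc2ccccc2)c(OC)c1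
A3 | alternative 1 | 5,7-bis(benzyloxy)-2-[4-(benzyloxy)-3-methoxyphenyl]-8-[(1R)-1-(4-benzyloxy-3,5-dimethoxyphenyl)ethyl]-4H-chromen-4-one | COc1cc(-c2cc(=O)c3c(OCc4ccccc4)cc(OCc4ccccc4)c([C@H](C)c4cc(OC)c(OCc5ccccc5)c(OC)c4)c3o2)ccc1OCc1ccccc1
A4 | alternative 2 | 3-(benzyloxy)cyclobut-2-en-1-one | O=C1CC(OCc2ccccc2)=C1
A5 | alternative 2 | {[(3R)-3-[4-(benzyloxy)-3,5-dimethoxyphenyl]but-1-yn-1-yl]oxy}tri(propan-2-yl)silane | CC(C)[Si](C(C)C)(C(C)C)OC#C[C@H](C)c1cc(OC)c(OCc2ccccc2)c(OC)c1
A6 | alternative 2 | 5-(benzyloxy)-2-[(1R)-1-(4-benzyloxy-3,5-dimethoxyphenyl)ethyl]-3-{[tri(propan-2-yl)silyl]oxy}phenol | Oc1cc(OCc2ccccc2)cc(O[Si](C(C)C)(C(C)C)C(C)C)c1[C@H](C)c1cc(OC)c(OCc2ccccc2)c(OC)c1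
A7 | alternative 3 | 4,6-bis(benzyloxy)-3-[(1R)-1-(4-benzyloxy-3,5-dimethoxyphenyl)ethyl]-2-hydroxybenzaldehyde | O=Cc1c(OCc2ccccc2)cc(OCc2ccccc2)c([C@H](C)c2cc(OC)c(OCc3ccccc3)c(OC)c2)c1O
A8 | alternative 3 | 2-[4-(benzyloxy)-3-methoxyphenyl]-2-oxoacetaldehyde | COc1cc(C(=O)C=O)ccc1OCc1ccccc1
A9 | alternative 3 | 5,7-bis(benzyloxy)-2-[4-(benzyloxy)-3-methoxyphenyl]-8-[(1R)-1-(4-benzyloxy-3,5-dimethoxyphenyl)ethyl]-3-hydroxy-4H-chromen-4-one | COc1cc(-c2oc3c([C@H](C)c4cc(OC)c(OCc5ccccc5)c(OC)c4)c(OCc4ccccc4)cc(OCc4ccccc4)c3c(=O)c2O)ccc1OCc1ccccc1
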